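## Retrosynthetic overview

- Numbering: C1 (bridgehead C–OH), C2 (guaiacyl CH), O3, C4H2, C5 (bridgehead CH), C6 (veratryl CH), O7, C8H2. Ring A = C1-C2-O3-C4-C5 and ring B = C1-C5-C6-O7-C8. The target is (1S,2R,5R,6S) with both aryl groups exo.
- Feature used: C1 is a tertiary carbinol bonded to C8, C5 and C2. With C2 raised to a lactone carbonyl this is an α-hydroxy ester, the retron of a benzilic ester rearrangement.
- Late disconnections: phenol O–Si; C2–O3 (closure through the benzylic cation, aryl exo); C2–H; C2–aryl (aryllithium 19 plus hydroxy lactone 16).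
- Key disconnection: in 16, C1–C8 and O3–C2 are broken and C8 is rejoined to C2. This gives the six-membered 1,2-dione 14 (ring O7-C8-C2-C1-C5-C6) carrying the C4 hydroxymethyl tether on C5. Dione 14 comes from the enantioselective hetero-Diels–Alder adduct 4 by hydroxymethylation at C5 and oxygenation at C2.
- Ring order: the pyranone ring forms in step 1. In step 8 it contracts to ring B while ring A closes as the lactone. Ring A is opened by the aryl nucleophile in step 10 and closed again as the ether in step 12.

Key step: step 8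

Assumption: (S)-BINOL/Ti(Oi-Pr)4 is taken to give (S)-4, by analogy with the facial sense of Ti–BINOL allylation of aldehydes. If the sense is opposite, (R)-BINOL is used and nothing else changes.

Assumption: diones 13 and 14 are written as diketones and share one number with their tautomers. They are expected to rest mainly as the enol toward C8 (a 5-hydroxy-2,3-dihydro-4H-pyran-4-one). Step 8 is therefore run with catalytic base and heat, not with stoichiometric strong base.

Target numbering is used for all intermediates.

## Route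

Step 1
Reactants: 1 veratraldehyde; 2 Danishefsky's diene
Product: 4 (S)-2-(3,4-dimethoxyphenyl)-2,3-dihydro-4H-pyran-4-one, via silylated aldol adduct 3 (not isolated)
Conditions: (S)-BINOL (20 mol %), Ti(Oi-Pr)4 (10 mol %), 4 Å MS, Et2O, −20 °C; then TFA (cat.), CH2Cl2, 0 °C; recrystallisation
Reagents that add atoms: none
Why: Catalytic enantioselective hetero-Diels–Alder reaction in its Mukaiyama aldol/cyclisation form; the chiral Ti Lewis acid shields one aldehyde face and sets C6 (S), and acid then closes 3 by oxa-Michael addition with loss of methanol.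

Step 2
Reactants: 4; 5 formaldehyde (monomer in THF, from cracked paraformaldehyde)
Product: 7 (2S,3R)-2-(3,4-dimethoxyphenyl)-3-(hydroxymethyl)-2,3-dihydro-4H-pyran-4-one (trans), via lithium dienolate 6 (not isolated)
Conditions: LDA (1.1 equiv), THF, −78 °C; CH2O/THF, −78 °C; AcOH quench at −78 °C
Reagents that add atoms: none
Why: Kinetic α′-deprotonation of the vinylogous ester followed by aldol addition to formaldehyde; the electrophile approaches C5 anti to the C6 aryl group and gives the trans, also thermodynamic, isomer (C5 R), while −78 °C throughout keeps the 2H-pyranolate 6 from ring opening.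

Step 3
Reactants: 7
Product: 8 (2S,3R)-3-[(tert-butyldimethylsilyloxy)methyl]-2-(3,4-dimethoxyphenyl)-2,3-dihydro-4H-pyran-4-one
Conditions: TBSCl, imidazole, CH2Cl2, 0 °C → rt
Reagents that add atoms: tert-butyldimethylsilyl chloride, CC(C)(C)[Si](C)(C)Cl
Why: Standard silylation of a primary alcohol under weakly basic conditions, which masks the tether oxygen and blocks dehydration of the β-hydroxy ketone.

Step 4
Reactants: 8
Product: 10 (2S,3R)-3-[(tert-butyldimethylsilyloxy)methyl]-2-(3,4-dimethoxyphenyl)-4-(trimethylsilyloxy)-3,6-dihydro-2H-pyran, via lithium enolate 9 (not isolated)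
Conditions: L-Selectride (1.05 equiv), THF, −78 °C; then TMSCl, Et3N, −78 → 0 °C; non-oxidative work-up, plug of Et3N-deactivated silica
Reagents that add atoms: trimethylsilyl chloride, C[Si](C)(C)Cl
Why: 1,4-reduction of the dihydropyranone by a bulky borohydride gives the enolate regiospecifically on the C2 side, and O-silylation fixes it as the C1=C2 silyl enol ether without touching C5 or C6.

Step 5
Reactants: 10
Product: 12 (2S,3R)-3-[(tert-butyldimethylsilyloxy)methyl]-2-(3,4-dimethoxyphenyl)-5-hydroxytetrahydro-4H-pyran-4-one (either configuration at the new carbinol), via silyloxy epoxide 11 (not isolated)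
Conditions: DMDO, acetone/CH2Cl2, −78 → 0 °C; then 10 % aq. citric acid, THF, rt
Reagents that add atoms: dimethyldioxirane, CC1(C)OO1
Why: Rubottom oxidation, that is epoxidation of the electron-rich enol ether and mild acid opening with loss of the TMS group, places oxygen on C2; the configuration of this carbinol is irrelevant because step 6 removes it.

Step 6
Reactants: 12
Product: 13 (5R,6S)-5-[(tert-butyldimethylsilyloxy)methyl]-6-(3,4-dimethoxyphenyl)dihydro-2H-pyran-3,4-dione
Conditions: Dess–Martin periodinane (1.1 equiv), CH2Cl2, 0 °C → rt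
Reagents that add atoms: none
Why: Dess–Martin oxidation of an acyloin to the 1,2-dione under non-basic conditions; C5, now next to a dione carbonyl, stays at its trans equilibrium position.

Step 7
Reactants: 13
Product: 14 (5R,6S)-6-(3,4-dimethoxyphenyl)-5-(hydroxymethyl)dihydro-2H-pyran-3,4-dione
Conditions: HF·pyridine, THF, 0 °C → rt
Reagents that add atoms: none
Why: Acidic fluoride desilylation frees the tether hydroxyl without forming an enolate, so retro-aldol and β-elimination pathways are not opened before the key step.

Step 8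
Reactants: 14
Product: 16 (1S,5R,6S)-6-(3,4-dimethoxyphenyl)-1-hydroxy-3,7-dioxabicyclo[3.3.0]octan-2-one, via bicyclic hemiketal 15 (not isolated)
Conditions: KOt-Bu (0.2 equiv), t-BuOH/PhMe (1:4), 0.02 M, rt → 70 °C; AcOH quench
Reagents that add atoms: none
Why: Proposed new method: 14 rests largely as its enol toward C8, which buffers the medium, and reacts through the minor diketo form: the C4 oxygen adds to the carbonyl flanked by C8 to give hemiketal 15, whose oxyanion folds down to the lactone carbonyl C2 while the C8–C2 bond shifts to the adjacent carbonyl carbon, and the resulting C1 alkoxide takes a proton from the next molecule of 14, so only catalytic base is needed. The closest known reaction types are the benzilic acid and benzilic ester rearrangements of cyclic 1,2-diketones and diosphenols, which contract the ring to 1-hydroxycycloalkanecarboxylic acid derivatives, and the saccharinic acid rearrangement of sugar diuloses; delivery of the alkoxide from a tether of the substrate onto a pyran-3,4-dione is not known. Ring A closes by the 5-exo-trig hemiketalisation and is kept as the γ-lactone, whereas ring B is formed by the 1,2-shift, which takes C2 out of the six-membered ring and leaves the tetrahydrofuran O7–C8–C1–C5–C6. C1, the only new stereocentre, is controlled by C5: the one-carbon tether reaches C2 only on the ring face that carries C4, C8 then migrates to the opposite face of the bridging carbonyl of 15, and OH-1 ends cis to H-5 (1S), the only fusion a bicyclo[3.3.0] lactone allows, while C5 stays trans to the veratryl group because that is its equilibrium position next to the ketone. Both regiochemical modes of a benzilic shift would lead to the same constitution, so the step needs facial selectivity at C1, which the tether secures, and chemoselectivity against retro-aldol loss of C4, β-elimination of O7 or of the C4 hydroxyl and attack by an outside nucleophile, which is secured by the absence of hydroxide or unhindered alkoxide, by the weak basicity of the enol-buffered medium and by the fact that the ketone of 15 has only a bridgehead α-hydrogen and cannot enolise. Exchange of an eclipsed 1,2-dione for an ester plus a carbinol drives the shift, and 16, which has no acidic C–H, is the sink of all the reversible equilibria before it.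

Step 9
Reactants: 17 4-bromo-2-methoxyphenol
Product: 18 (4-bromo-2-methoxyphenoxy)(tert-butyl)dimethylsilane
Conditions: TBSCl, imidazole, DMF, rt
Reagents that add atoms: tert-butyldimethylsilyl chloride, CC(C)(C)[Si](C)(C)Cl
Why: Standard phenol silylation; a silyl ether is chosen over a benzyl ether so that the final deprotection cannot hydrogenolyse the benzylic C2–O3 and C6–O7 bonds.

Step 10
Reactants: 16; 18
Product: 20 [4-(tert-butyldimethylsilyloxy)-3-methoxyphenyl][(3S,4R,5S)-5-(3,4-dimethoxyphenyl)-3-hydroxy-4-(hydroxymethyl)tetrahydrofuran-3-yl]methanone (in equilibrium with its lactol), via aryllithium 19 (not isolated)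
Conditions: 18 (2.4 equiv), n-BuLi (2.3 equiv), THF, −78 °C; then 16, −78 °C; AcOH quench at −78 °C
Reagents that add atoms: none
Why: Bromine–lithium exchange and addition of an aryllithium to a γ-lactone; the first equivalent of 19 only deprotonates the C1 hydroxyl, the second adds to C2, and the chelated tetrahedral adduct holds at −78 °C until the quench, which holds back a second addition and leaves all stereocentres untouched.

Step 11
Reactants: 20
Product: 21 (3S,4R,5S)-3-{[4-(tert-butyldimethylsilyloxy)-3-methoxyphenyl](hydroxy)methyl}-5-(3,4-dimethoxyphenyl)-4-(hydroxymethyl)tetrahydrofuran-3-ol (either configuration at the new C2 carbinol)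
Conditions: NaBH4, EtOH/THF, 0 °C
Reagents that add atoms: none
Why: Borohydride reduction of the aryl ketone drawn from the lactol equilibrium; both C2 carbinol epimers are acceptable because C2 becomes planar in step 12.

Step 12
Reactants: 21
Product: 22 (1S,2R,5R,6S)-2-[4-(tert-butyldimethylsilyloxy)-3-methoxyphenyl]-6-(3,4-dimethoxyphenyl)-3,7-dioxabicyclo[3.3.0]octan-1-ol
Conditions: CSA (10 mol %), CH2Cl2, −20 → 0 °C
Reagents that add atoms: none
Why: Acid-catalysed SN1 cycloetherification, the usual furofuran closure: the secondary carbinol ionises to the p-silyloxybenzyl cation, the C4 hydroxyl captures it 5-exo-trig, and C2 (R) is set because the aryl group turns to the convex face beside the small C1 hydroxyl and away from C8 and ring B, so both epimers of 21 converge.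

Step 13
Reactants: 22
Product: 23 (1S,2R,5R,6S)-6-(3,4-dimethoxyphenyl)-2-(4-hydroxy-3-methoxyphenyl)-3,7-dioxabicyclo[3.3.0]octan-1-ol (target)
Conditions: TBAF (1.1 equiv), AcOH (1.1 equiv), THF, 0 °C
Reagents that add atoms: none
Why: Buffered fluoride cleavage of the aryl silyl ether, which affects neither the benzylic ethers nor the tertiary alcohol nor any stereocentre.

## Compound list

1 | veratraldehyde | COc1ccc(C=O)cc1OC | starting material
2 | Danishefsky's diene | CO/C=C/C(=C)O[Si](C)(C)C | starting material
3 | (S,E)-5-(3,4-dimethoxyphenyl)-1-methoxy-5-(trimethylsilyloxy)pent-1-en-3-one | CO/C=C/C(=O)C[C@H](O[Si](C)(C)C)c1ccc(OC)c(OC)c1 | intermediate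
4 | (S)-2-(3,4-dimethoxyphenyl)-2,3-dihydro-4H-pyran-4-one | O=C1C=CO[C@H](c2ccc(OC)c(OC)c2)C1 | intermediate
5 | formaldehyde | C=O | starting material
6 | lithium (S)-2-(3,4-dimethoxyphenyl)-2H-pyran-4-olate | [Li]OC1=C[C@@H](c2ccc(OC)c(OC)c2)OC=C1 | intermediate
7 | (2S,3R)-2-(3,4-dimethoxyphenyl)-3-(hydroxymethyl)-2,3-dihydro-4H-pyran-4-one | O=C1C=CO[C@H](c2ccc(OC)c(OC)c2)[C@H]1CO | intermediate
8 | TBS ether of 7 | O=C1C=CO[C@H](c2ccc(OC)c(OC)c2)[C@H]1CO[Si](C)(C)C(C)(C)C | intermediate
9 | lithium enolate from 1,4-reduction of 8 | [Li]OC1=CCO[C@H](c2ccc(OC)c(OC)c2)[C@H]1CO[Si](C)(C)C(C)(C)C | intermediate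
10 | TMS enol ether (3,6-dihydro-2H-pyran) | C[Si](C)(C)OC1=CCO[C@H](c2ccc(OC)c(OC)c2)[C@H]1CO[Si](C)(C)C(C)(C)C | intermediate
11 | silyloxy epoxide of 10 (epoxide face not specified) | C[Si](C)(C)OC12OC1CO[C@H](c3ccc(OC)c(OC)c3)[C@H]2CO[Si](C)(C)C(C)(C)C | intermediate
12 | α-hydroxy ketone (carbinol centre not specified) | O=C1C(O)CO[C@H](c2ccc(OC)c(OC)c2)[C@H]1CO[Si](C)(C)C(C)(C)C | intermediate
13 | (5R,6S)-5-[(tert-butyldimethylsilyloxy)methyl]-6-(3,4-dimethoxyphenyl)dihydro-2H-pyran-3,4-dione | O=C1CO[C@H](c2ccc(OC)c(OC)c2)[C@@H](CO[Si](C)(C)C(C)(C)C)C1=O | intermediate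
14 | (5R,6S)-6-(3,4-dimethoxyphenyl)-5-(hydroxymethyl)dihydro-2H-pyran-3,4-dione | O=C1CO[C@H](c2ccc(OC)c(OC)c2)[C@@H](CO)C1=O | intermediate
15 | (1R,2S,5S)-2-(3,4-dimethoxyphenyl)-5-hydroxy-3,6-dioxabicyclo[3.2.1]octan-8-one | O[C@@]12CO[C@H](c3ccc(OC)c(OC)c3)[C@@H](CO1)C2=O | intermediate
16 | (1S,5R,6S)-6-(3,4-dimethoxyphenyl)-1-hydroxy-3,7-dioxabicyclo[3.3.0]octan-2-one | O[C@]12CO[C@H](c3ccc(OC)c(OC)c3)[C@H]1COC2=O | intermediate
17 | 4-bromo-2-methoxyphenol | COc1cc(Br)ccc1O | starting material
18 | (4-bromo-2-methoxyphenoxy)(tert-butyl)dimethylsilane | COc1cc(Br)ccc1O[Si](C)(C)C(C)(C)C | intermediate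
19 | 4-(tert-butyldimethylsilyloxy)-3-methoxyphenyllithium | COc1cc([Li])ccc1O[Si](C)(C)C(C)(C)C | intermediate
20 | keto diol (open form of the lactol) | O=C(c1ccc(O[Si](C)(C)C(C)(C)C)c(OC)c1)[C@@]1(O)CO[C@H](c2ccc(OC)c(OC)c2)[C@H]1CO | intermediate
21 | triol (C2 carbinol not specified) | OC(c1ccc(O[Si](C)(C)C(C)(C)C)c(OC)c1)[C@@]1(O)CO[C@H](c2ccc(OC)c(OC)c2)[C@H]1CO | intermediate
22 | O-TBS ether of the target | COc1cc([C@H]2OC[C@@H]3[C@@H](c4ccc(OC)c(OC)c4)OC[C@]23O)ccc1O[Si](C)(C)C(C)(C)C | intermediate
23 | CNP0141816.1 | COc1cc([C@H]2OC[C@@H]3[C@@H](c4ccc(OC)c(OC)c4)OC[C@]23O)ccc1O | target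

Total step count: 13. Longest linear sequence: 12 (steps 1–8 and 10–13, from veratraldehyde).

## Steps most likely to fail

**1. Step 8 (key step).**
- What may go wrong: the enolate resting state may be too stable for the diketo/hemiketal manifold to be reached below the temperature at which other processes take over.
- These processes are retro-aldol loss of the C4 carbon, β-elimination with opening of the pyran ring (which would erase C5 and C6), and reversible oxa-Michael addition of the tether to C8.
- The fallback uses known chemistry, a Wolff ring contraction followed by enolate hydroxylation. It sets out from 8 and comes back at 16.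
- Compound 8 is reduced with L-Selectride and quenched with a proton source to give (2S,3R)-3-[(tert-butyldimethylsilyloxy)methyl]-2-(3,4-dimethoxyphenyl)tetrahydro-4H-pyran-4-one F1.
- Kinetic enolisation at the unsubstituted α-carbon (LiHMDS, −78 °C) and acylation with 2,2,2-trifluoroethyl trifluoroacetate give the 5-trifluoroacetyl ketone F2.
- Detrifluoroacetylative diazo transfer (MsN3, Et3N, H2O, MeCN) converts it into the 5-diazo ketone F3.
- Photolysis in MeOH (Wolff rearrangement) contracts the ring to methyl (4R,5S)-4-[(tert-butyldimethylsilyloxy)methyl]-5-(3,4-dimethoxyphenyl)tetrahydrofuran-3-carboxylate F4.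
- HF·pyridine, then catalytic DBU in warm toluene, equilibrates the ester-bearing centre and lactonises the cis isomer to (1R,5R,6S)-6-(3,4-dimethoxyphenyl)-3,7-dioxabicyclo[3.3.0]octan-2-one F5.
- KHMDS at −78 °C followed by 2-(phenylsulfonyl)-3-phenyloxaziridine (Davis hydroxylation) places the hydroxyl on C1 from the convex face and gives 16.

**2. Step 12.**
- What may go wrong: poor facial selectivity in the capture of the C2 cation.
- The veratryl C6–O7 ether may ionise competitively, with epimerisation at C6.
- A pinacol-type shift from the neighbouring C1 carbinol is also possible.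
- The fallback brings the aryl group in as the nucleophile on the ring-A oxocarbenium ion, so that the convex face dictates an exo aryl. It sets out from 16 and comes back at 22, bypassing steps 10–12.
- DIBAL-H (CH2Cl2, −78 °C) reduces 16 to the lactol (1S,5R,6S)-6-(3,4-dimethoxyphenyl)-3,7-dioxabicyclo[3.3.0]octane-1,2-diol F6.
- Ac2O/pyridine acetylates only the anomeric hydroxyl and gives the 2-acetate F7.
- Transmetalation of 19 with ZnBr2 (0.5 equiv) gives bis[4-(tert-butyldimethylsilyloxy)-3-methoxyphenyl]zinc F8.
- Excess F8 and F7 with BF3·OEt2 (PhMe/CH2Cl2, −40 °C) react in a C-glycosylation-type arylation and should deliver 22. The zinc alkoxide formed at the C1 hydroxyl sits on the same convex face.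

**3. Step 2.**
- What may go wrong: opening of the 2H-pyranolate 6, electrocyclic or by E1cB, with loss of enantiopurity.
- Double aldol addition, dehydration of the aldol, or polymerisation of formaldehyde before it reacts may also occur.
- The fallback brings C4 in on the diene, so that no enolate of the chiral pyranone is needed. It sets out from 1 and comes back at 8.
- Commercial (E)-4-methoxybut-3-en-2-one F9 is deprotonated at its methyl group (LDA, −78 °C) and treated with 5 to give (E)-5-hydroxy-1-methoxypent-1-en-3-one F10.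
- TBSCl/imidazole converts it into (E)-5-(tert-butyldimethylsilyloxy)-1-methoxypent-1-en-3-one F11.
- TMSOTf/Et3N then gives (1E,3Z)-5-(tert-butyldimethylsilyloxy)-1-methoxy-3-(trimethylsilyloxy)penta-1,3-diene F12.
- The Ti–BINOL hetero-Diels–Alder/TFA protocol of step 1 with 1 should give 8 together with its cis epimer at C5, (2S,3S)-3-[(tert-butyldimethylsilyloxy)methyl]-2-(3,4-dimethoxyphenyl)-2,3-dihydro-4H-pyran-4-one F13.
- F13 is separated and equilibrated to 8 with a mild amine base.

## Further compounds

F1 | step 8 | (2S,3R)-3-[(tert-butyldimethylsilyloxy)methyl]-2-(3,4-dimethoxyphenyl)tetrahydro-4H-pyran-4-one | O=C1CCO[C@H](c2ccc(OC)c(OC)c2)[C@H]1CO[Si](C)(C)C(C)(C)C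
F2 | step 8 | 5-trifluoroacetyl derivative of F1 | O=C1C(C(=O)C(F)(F)F)CO[C@H](c2ccc(OC)c(OC)c2)[C@H]1CO[Si](C)(C)C(C)(C)C
F3 | step 8 | 5-diazo derivative of F1 | O=C1C(=[N+]=[N-])CO[C@H](c2ccc(OC)c(OC)c2)[C@H]1CO[Si](C)(C)C(C)(C)C
F4 | step 8 | methyl (4R,5S)-4-[(tert-butyldimethylsilyloxy)methyl]-5-(3,4-dimethoxyphenyl)tetrahydrofuran-3-carboxylate | COC(=O)C1CO[C@H](c2ccc(OC)c(OC)c2)[C@H]1CO[Si](C)(C)C(C)(C)C
F5 | step 8 | (1R,5R,6S)-6-(3,4-dimethoxyphenyl)-3,7-dioxabicyclo[3.3.0]octan-2-one | O=C1OC[C@H]2[C@@H]1CO[C@@H]2c1ccc(OC)c(OC)c1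
F6 | step 12 | (1S,5R,6S)-6-(3,4-dimethoxyphenyl)-3,7-dioxabicyclo[3.3.0]octane-1,2-diol | O[C@]12CO[C@H](c3ccc(OC)c(OC)c3)[C@H]1COC2O
F7 | step 12 | 2-acetate of F6 | O[C@]12CO[C@H](c3ccc(OC)c(OC)c3)[C@H]1COC2OC(C)=O
F8 | step 12 | bis[4-(tert-butyldimethylsilyloxy)-3-methoxyphenyl]zinc | COc1cc([Zn]c2ccc(O[Si](C)(C)C(C)(C)C)c(OC)c2)ccc1O[Si](C)(C)C(C)(C)C
F9 | step 2 | (E)-4-methoxybut-3-en-2-one (commercial) | CO/C=C/C(C)=O
F10 | step 2 | (E)-5-hydroxy-1-methoxypent-1-en-3-one | CO/C=C/C(=O)CCO
F11 | step 2 | (E)-5-(tert-butyldimethylsilyloxy)-1-methoxypent-1-en-3-one | CO/C=C/C(=O)CCO[Si](C)(C)C(C)(C)C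
F12 | step 2 | (1E,3Z)-5-(tert-butyldimethylsilyloxy)-1-methoxy-3-(trimethylsilyloxy)penta-1,3-diene | CO/C=C/C(O[Si](C)(C)C)=C/CO[Si](C)(C)C(C)(C)C
F13 | step 2 | (2S,3S)-3-[(tert-butyldimethylsilyloxy)methyl]-2-(3,4-dimethoxyphenyl)-2,3-dihydro-4H-pyran-4-one | O=C1C=CO[C@H](c2ccc(OC)c(OC)c2)[C@@H]1CO[Si](C)(C)C(C)(C)C
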